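- The constant to freeze is the turnover rate, moles of E per hour per mole of G charged. Sunday's E climbs almost straight from 3.00 h to 12.0 h (a zero-order stretch), and that slope gives 0.842 /h.

| setting | Monday's | Saturday's | Sunday's | flask |
|---|---|---|---|---|
| D | 0.12 M | 0.19 M | 0.25 M | 0.25 M |
| G | 19 mM | 19 mM | 9.5 mM | 19 mM |
| remark | run made earlier | run made earlier | run made earlier |  |
| time |  |  |  | 15 h |

| run | time / h | E / % |
|---|---|---|
| Monday's | 0.667 | 6.8 |
| Monday's | 2.00 | 24.0 |
| Monday's | 3.00 | 34.7 |
| Monday's | 5.00 | 52.4 |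
| Monday's | 8.00 | 73.3 |
| Monday's | 10.0 | 80.7 |
| Monday's | 12.0 | 86.1 |
| Saturday's | 1.00 | 8.2 |
| Saturday's | 1.33 | 12.1 |
| Saturday's | 2.00 | 17.0 |
| Saturday's | 3.00 | 27.5 |
| Saturday's | 5.00 | 42.9 |
| Saturday's | 8.00 | 61.7 |
| Saturday's | 12.0 | 76.8 |
| Sunday's | 1.00 | 3.0 |
| Sunday's | 3.00 | 11.9 |
| Sunday's | 6.00 | 22.4 |
| Sunday's | 8.00 | 29.3 |
| Sunday's | 12.0 | 40.7 |

(standard deviation of a reading: 0.5 percentage points)

- the earlier runs were read with a standard deviation of 0.5 percentage points

- amount of E in percent of the D charged, at 1.5 h, 5.0 h and 15 h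

- Start with the main step. I take the rate as proportional to G, so the flask, with Sunday's D and twice its G, runs Sunday's clock at twice the speed. Its reading at 1.5 h is then Sunday's at 3.00 h, 11.9 %.
- Your time constant for the flask is the run-out time, D charged over turnover rate times G, 15.6 h. The straight line from that point gives 34.3 % at 5.0 h and 98.4 % at 15 h.
- Now add the bend. Monday's run has the flask's G and starts at 0.12 M, so for this step I count [D] simply as the charge minus E, a simplification that leaves out any D held elsewhere. Once that counted [D] comes down to 0.12 M, at about 7.77 h on my line, I let the flask repeat Monday's curve. That lowers 15 h to 84.6 %.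
- Then add the rest. The same splice on Saturday's run, which by the same count comes down to 0.12 M at 4.21 h, gives 82.2 % at 12.0 h, but the reading is 76.8 %. So by this count 10.3 mM of D is missing from E.
- I assume that loss goes as [D]² along a straight fall, so it scales with the difference of the cubes of [D]. My figure for 15 h then drops to 73.5 %.
- The forecast reads 11.3 %, 36.5 % and 80.5 %, which at the end is more than my figure, and says “I shaded the last value slightly down”.
- The flask gives 10.9 %, 36.1 % and 75.3 %. At 15.0 h, 17.9 % of the D charged stands as Q, each Q counted as two D, and 4.6 % is left as D.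

    D + G ⇌ X (K = 11.0 /M, k = 120 /M/h)
    X ⇌ L (K = 3.00, k = 2.39 /h)
    L ⇌ G + E (K = 17.0 M, k = 4.85 /h)
    2 D → Q (k = 0.125 /M/h)
    D + E → J (k = 0.0132 /M/h)

- Between 1.5 h and 5.0 h the flask turned over at 0.947 /h, against the 0.842 /h frozen from Sunday's run.
- Put 0.842 /h on Saturday's run: starting from its 17.0 % at 2.00 h, the slope gives 42.3 % at 5.00 h, and the reading there is 42.9 %.

All runs are calculated on assumed constants; noise was put on by code.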